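A small charge of free catalyst, 1.0 mM, sorts a racemate in this flask, and I reckon with the fraction of each substrate left, not with the product made.

in all of them: left-handed substrate 0.10 M; right-handed substrate 0.10 M

|  | partner | protic impurity | free catalyst | remark | time |
|---|---|---|---|---|---|
| elm | 0.15 M | 0.030 M | 1.4 mM | run made earlier |  |
| cedar | 0.15 M | 0.030 M | 2.2 mM | run made earlier |  |
| oak | 0.075 M | 0.030 M | 1 mM | run made earlier |  |
| flask | 0.150 M | 0.0300 M | 1.0 mM |  | 25 min |

| run | time / min | right-handed substrate / % | left-handed substrate / % | left-handed product / % |
|---|---|---|---|---|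
| elm | 4.00 | 48.2 | 7.0 | 42.6 |
| elm | 8.00 | 45.8 | 1.1 | 48.9 |
| elm | 12.0 | 44.2 | 1.6 | 49.3 |
| elm | 15.0 | 43.6 | 0 | 50.3 |
| cedar | 4.00 | 46.7 | 4.3 | 47.4 |
| cedar | 8.00 | 43.9 | 0 | 49.4 |
| cedar | 12.0 | 42.9 | 0.6 | 50.5 |
| cedar | 15.0 | 40.8 | 0 | 49.6 |
| oak | 4.00 | 49.0 | 35.2 | 14.5 |
| oak | 8.00 | 49.3 | 29.8 | 19.5 |
| oak | 12.0 | 49.5 | 29.3 | 20.4 |
| oak | 15.0 | 49.7 | 27.7 | 21.2 |

(readings scatter by 0.5 percentage points)

- whether the excess of right-handed substrate over left-handed substrate among what is left of the two reaches 80 % by 25 min (yes / no)
- the highest excess of right-handed substrate over left-handed substrate among what is left of the two up to 25 min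

- free catalyst is single-handed; left-handed substrate and right-handed substrate are mirror images of each other, charged as a racemate, each of them at the stated concentration

The elm and cedar readings at 4.00 min, pooled, give 42.1. This reading is my selectivity factor s, the logarithm of the fraction of left-handed substrate left over the logarithm of the fraction of right-handed substrate left.

I turn the settings in turn. Partner comes first. By hand, [partner] minus [protic impurity] is what can react. In oak that is 22.5 % of the substrates charged, and oak's left-handed product reads 21.2 %, so partner is oak's limiting reagent. In the flask the same difference is 60.0 %, and 0.120 M exceeds 0.10 M, so the left-handed substrate can go.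

Catalyst comes next. By hand I assume the clock runs with catalyst, so I compare catalyst times time. Cedar shows 83.1 % excess at 4.00 min, and the flask matches that catalyst-time at 8.80 min, so I say yes.

By 25 min the flask has more catalyst-time than elm's last reading. Elm's left-handed reading there, 0 %, says little against a scatter of 0.5 percentage points, but its right-handed reading, 43.6 %, is usable. Raised to the power s, its fraction left gives left-handed substrate 0.156 %, so I reckon an excess near 99.3 %.

The forecast says yes and 99 %, and adds that “the excess keeps rising until partner runs out”.

The flask gives yes and 99.1 %, passing 80 % at 6.95 min with right-handed substrate left at 47.2 % of the two substrates charged together.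

    free catalyst + left-handed substrate ⇌ catalyst intermediate A (K = 160 L mol⁻¹, k = 810 L mol⁻¹ s⁻¹)
    free catalyst + right-handed substrate ⇌ catalyst intermediate B (K = 9.00 L mol⁻¹, k = 550 L mol⁻¹ s⁻¹)
    partner + catalyst intermediate A → free catalyst + left-handed product (k = 5.40 L mol⁻¹ s⁻¹)
    partner + catalyst intermediate B → free catalyst + right-handed product (k = 2.20 L mol⁻¹ s⁻¹)
    partner + protic impurity → quenched reagent (k = 11.0 L mol⁻¹ s⁻¹)
    partner + free catalyst → spent catalyst (k = 0.0680 L mol⁻¹ s⁻¹)

Free catalyst binds the left-handed substrate more strongly by a factor 17.8, and the rate constant of catalyst intermediate A with partner is larger than that of catalyst intermediate B by a factor 2.45. At 25.0 min the flask keeps 87 % of its right-handed charge, which s turns into 0.315 % of the left-handed charge, against 0.40 % in the flask. At twice the dilution the excess ends at 87.7 %, and s places that thin flask's right-handed substrate near 46.8 %.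

(The runs are calculated for substances that don't exist; the scatter is artificial.)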